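The Z‑trisubstituted alkene is made inside a ring. In the target, the hydroxymethyl carbon, both carbons of the Z‑alkene, the allylic CH2, butenolide C5 and the oxygen on C5 lie in a row of six atoms with the CH2OH cis to that CH2; joined through an ester they are a 3,6‑disubstituted 5,6‑dihydropyran‑2‑one. Ring‑closing metathesis of a 2‑methylene ester of the (S)‑C5 homoallylic carbinol builds this lactone, making the alkene and fixing its geometry in one operation. The precursor is the ester of the ring A 2‑methyleneoctenoic acid with (S)‑2‑(silyloxymethyl)hexa‑1,5‑dien‑3‑ol. Hydride then frees CH2OH and the C5 oxygen, which is acylated again to close the butenolide.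

Key step: step 14

Remark on the chemistry: both stereocentres of the target are (S), the ring A carbinol and butenolide C5. In 20 and 21 the carbinol carbon has the same spatial arrangement as C5 of the target, and the acid part carries two CH2 groups between the E‑alkene and the methylene‑bearing carbon. TBS = tert‑butyldimethylsilyl; "ring A unit" = (3S)‑3‑(TBS‑oxy)‑2,6,6‑trimethylcyclohex‑1‑en‑1‑yl.

Step 1
Reactants: 1 dihydro‑β‑ionone [4‑(2,6,6‑trimethylcyclohex‑1‑en‑1‑yl)butan‑2‑one]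
Product: 3 2‑(but‑3‑yn‑1‑yl)‑1,3,3‑trimethylcyclohex‑1‑ene, via enol phosphate 2 (not isolated)
Conditions: LDA (1.05 equiv), THF, −78 °C; ClP(O)(OEt)2, −78 °C → rt; LDA (2.3 equiv), −78 °C → rt; H2O
Reagents that add atoms: none
Why: Negishi alkyne synthesis, in which kinetic deprotonation of the methyl group gives the terminal enolate, whose diethyl enol phosphate is eliminated by excess amide base to the terminal alkyne (held as the lithium acetylide until work‑up).

Step 2
Reactants: 3 2‑(but‑3‑yn‑1‑yl)‑1,3,3‑trimethylcyclohex‑1‑ene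
Product: 4 3‑(but‑3‑yn‑1‑yl)‑2,4,4‑trimethylcyclohex‑2‑en‑1‑one
Conditions: CrO3 (15 equiv), 3,5‑dimethylpyrazole (15 equiv), CH2Cl2, −20 °C
Reagents that add atoms: chromium trioxide, O=[Cr](=O)=O
Why: Allylic oxidation by the hexavalent chromium–3,5‑dimethylpyrazole complex should convert the ring CH2 next to the methyl‑bearing alkene carbon into the conjugated ketone, because the side‑chain allylic CH2 is shielded by the geminal methyl groups and the alkyne is not attacked by this oxidant at −20 °C.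

Step 3
Reactants: 4 3‑(but‑3‑yn‑1‑yl)‑2,4,4‑trimethylcyclohex‑2‑en‑1‑one
Product: 5 (S)‑3‑(but‑3‑yn‑1‑yl)‑2,4,4‑trimethylcyclohex‑2‑en‑1‑ol
Conditions: (R)‑2‑methyl‑CBS‑oxazaborolidine (0.2 equiv), catecholborane (1.8 equiv), toluene, −78 °C; MeOH
Reagents that add atoms: none
Why: Corey–Bakshi–Shibata reduction, in which the (R)‑oxazaborolidine binds the carbonyl oxygen anti to the fully substituted alkene carbon (the large flank) and hydride is delivered to the face that gives the (S)‑carbinol, the mirror image of the (S)‑catalyst/acetophenone case, while catecholborane leaves the alkyne untouched at −78 °C.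

Step 4
Reactants: 5 (S)‑3‑(but‑3‑yn‑1‑yl)‑2,4,4‑trimethylcyclohex‑2‑en‑1‑ol
Product: 6 (S)‑[3‑(but‑3‑yn‑1‑yl)‑2,4,4‑trimethylcyclohex‑2‑en‑1‑yl]oxy‑TBS (the TBS ether of 5)
Conditions: TBSCl, imidazole, DMF, rt
Reagents that add atoms: tert‑butyldimethylsilyl chloride, CC(C)(C)[Si](C)(C)Cl
Why: Imidazole‑promoted silylation of a secondary allylic alcohol masks the ring A hydroxyl against the organoaluminium, bromination and base steps that follow.

Step 5
Reactants: 6 TBS ether of 5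
Product: 9 (E)‑6‑(ring A unit)‑4‑methylhex‑3‑en‑1‑ol, via alkenyldimethylalane 7 (not isolated), via lithium alkenylaluminate 8 (not isolated)
Conditions: AlMe3 (2.5 equiv), Cp2ZrCl2 (0.25 equiv), CH2Cl2, 0 °C → rt; volatiles removed; n‑BuLi, hexane/THF, −30 °C; oxirane, −30 → 0 °C; H2O, aq. KNaC4H4O6
Reagents that add atoms: trimethylaluminium, C[Al](C)C; oxirane, C1CO1
Why: Zirconium‑catalysed Negishi methylalumination adds methyl and aluminium syn across the terminal alkyne with aluminium on the terminal carbon, and the derived lithium alkenylaluminate opens oxirane with retention at the alkenyl carbon, which fixes the E‑trisubstituted alkene.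

Step 6
Reactants: 9 (E)‑6‑(ring A unit)‑4‑methylhex‑3‑en‑1‑ol
Product: 10 (E)‑1‑bromo‑6‑(ring A unit)‑4‑methylhex‑3‑ene
Conditions: CBr4, PPh3, 2,6‑lutidine, CH2Cl2, 0 °C
Reagents that add atoms: carbon tetrabromide, BrC(Br)(Br)Br
Why: Appel bromination replaces the primary hydroxyl by SN2 displacement of the alkoxyphosphonium ion under buffered conditions that spare the allylic silyl ether and both alkenes.

Step 7
Reactants: 10 (E)‑1‑bromo‑6‑(ring A unit)‑4‑methylhex‑3‑ene; 11 triethyl phosphonoacetate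
Product: 12 ethyl (E)‑2‑(diethoxyphosphoryl)‑8‑(ring A unit)‑6‑methyloct‑5‑enoate (both C2 epimers)
Conditions: NaH (2.3 equiv), 11 (2.5 equiv), DMF, 0 °C → rt; then 10, 60 °C
Reagents that add atoms: none
Why: SN2 C‑alkylation of the sodium salt of the phosphonoacetate by a primary bromide, run with an excess of the soft carbanion so that dialkylation and E2 elimination to the diene are held back.

Step 8
Reactants: 12 ethyl (E)‑2‑(diethoxyphosphoryl)‑8‑(ring A unit)‑6‑methyloct‑5‑enoate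
Product: 13 ethyl (E)‑8‑(ring A unit)‑6‑methyl‑2‑methyleneoct‑5‑enoate
Conditions: 37% aq. HCHO, K2CO3, THF/H2O, 65 °C
Reagents that add atoms: formaldehyde, C=O
Why: Horner–Wadsworth–Emmons olefination with formaldehyde under mild carbonate conditions converts the α‑alkyl phosphonoacetate into the 2‑methylene ester, and no stereochemical question arises.

Step 9
Reactants: 13 ethyl (E)‑8‑(ring A unit)‑6‑methyl‑2‑methyleneoct‑5‑enoate
Product: 14 (E)‑8‑(ring A unit)‑6‑methyl‑2‑methyleneoct‑5‑enoic acid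
Conditions: LiOH, THF/H2O, 40 °C; then 1 M HCl to pH 4, 0 °C
Reagents that add atoms: lithium hydroxide, [Li+].[OH-]
Why: Saponification of the ethyl ester should be clean because the α‑substituted acrylate is a poor Michael acceptor for hydroxide and the silyl ether is stable to base.

Step 10
Reactants: 15 2‑methylenepropane‑1,3‑diol
Product: 16 2‑[(TBS‑oxy)methyl]prop‑2‑en‑1‑ol
Conditions: NaH (1.0 equiv), THF, 0 °C → rt; TBSCl (1.0 equiv)
Reagents that add atoms: tert‑butyldimethylsilyl chloride, CC(C)(C)[Si](C)(C)Cl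
Why: Monosilylation of a symmetrical diol through its sparingly soluble monosodium alkoxide, both hydroxyls being equivalent.

Step 11
Reactants: 16 2‑[(TBS‑oxy)methyl]prop‑2‑en‑1‑ol
Product: 17 2‑[(TBS‑oxy)methyl]prop‑2‑enal
Conditions: MnO2 (15 equiv), CH2Cl2, rt
Reagents that add atoms: none
Why: MnO2 oxidation of an allylic alcohol gives the 2‑substituted acrolein under neutral conditions that leave the silyl ether alone; the aldehyde is used at once because it polymerizes on standing.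

Step 12
Reactants: 17 2‑[(TBS‑oxy)methyl]prop‑2‑enal
Product: 19 (S)‑2‑[(TBS‑oxy)methyl]hexa‑1,5‑dien‑3‑ol, via allyl borinate 18 (not isolated)
Conditions: Ipc2B(allyl) of the appropriate hand for the (S)‑carbinol [from Ipc2BOMe; salt‑free pentane solution], Et2O, −78 °C; then 3 M NaOH, 30% H2O2, 0 °C → rt
Reagents that add atoms: B‑allyldiisopinocampheylborane, C=CCB(C1CC2CC(C1C)C2(C)C)C1CC2CC(C1C)C2(C)C
Why: Brown asymmetric allylboration, in whose chair Zimmerman–Traxler transition state the isopinocampheyl groups of the chosen enantiomer direct allyl transfer to the Si face of the aldehyde and so set the (S)‑carbinol, which oxidative work‑up then frees.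

Step 13
Reactants: 14 (E)‑8‑(ring A unit)‑6‑methyl‑2‑methyleneoct‑5‑enoic acid; 19 (S)‑2‑[(TBS‑oxy)methyl]hexa‑1,5‑dien‑3‑ol
Product: 20 (S)‑2‑[(TBS‑oxy)methyl]hexa‑1,5‑dien‑3‑yl (E)‑8‑(ring A unit)‑6‑methyl‑2‑methyleneoct‑5‑enoate
Conditions: DCC, DMAP (0.2 equiv), CH2Cl2, 0 °C → rt
Reagents that add atoms: none
Why: Steglich esterification (carbodiimide activation with acyl transfer by DMAP) joins the 2‑substituted acrylic acid to the secondary alcohol without touching the carbinol stereocentre.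

Step 14
Reactants: 20 (S)‑2‑[(TBS‑oxy)methyl]hexa‑1,5‑dien‑3‑yl (E)‑8‑(ring A unit)‑6‑methyl‑2‑methyleneoct‑5‑enoate
Product: 21 (S)‑6‑[3‑(TBS‑oxy)prop‑1‑en‑2‑yl]‑3‑[(E)‑6‑(ring A unit)‑4‑methylhex‑3‑en‑1‑yl]‑5,6‑dihydro‑2H‑pyran‑2‑one
Conditions: second‑generation Grubbs catalyst RuCl2(=CHPh)(PCy3)(H2IMes) (10 mol %), CH2Cl2 (0.003 M), 40 °C
Reagents that add atoms: none
Why: The benzylidene catalyst exchanges onto the monosubstituted allyl terminus, the new alkylidene adds across the ester's α‑methylene group, and cycloreversion of the ruthenacyclobutane expels ethene and leaves the C3=C4 bond of the lactone (Chauvin mechanism). The closest known reaction type is ring‑closing metathesis of α‑substituted acrylates of homoallylic alcohols to 3‑substituted 5,6‑dihydropyran‑2‑ones. The single ring closes by joining the two alkene termini of the s‑cis ester, so that the new trisubstituted double bond is endocyclic in a six‑membered ring. No stereocentre is created and the (S)‑carbinol carbon, now C6, is not touched. Two things must be controlled, which of the five C=C bonds react and the geometry of the new one: the ring A alkene and the E‑alkene are tetra‑ and trisubstituted and far from the ester, the 2‑(silyloxymethyl)vinyl group could only give a cyclobutene with the allyl alkylidene or a tetrasubstituted butenolide alkene with the methylene ester, and a six‑membered ring accommodates only the cis alkene, which puts the carbonyl carbon and the ring CH2 on the same side as the Z‑alkene of the target requires. High dilution holds back intermolecular metathesis of the allyl groups.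

Step 15
Reactants: 21 the 3,6‑disubstituted 5,6‑dihydro‑2H‑pyran‑2‑one
Product: 22 (2Z,5S)‑7‑(TBS‑oxy)‑6‑methylene‑2‑[(E)‑6‑(ring A unit)‑4‑methylhex‑3‑en‑1‑yl]hept‑2‑ene‑1,5‑diol
Conditions: i‑Bu2AlH (4 equiv), CH2Cl2, −78 → 0 °C; aq. KNaC4H4O6
Reagents that add atoms: none
Why: i‑Bu2AlH reduces the unsaturated lactone in the 1,2 sense through the lactol to the primary allylic alcohol and the free C5 carbinol, the alkene keeping the cis geometry imposed by the ring.

Step 16
Reactants: 22 the Z‑diol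
Product: 23 (2Z,5S)‑1,7‑bis(TBS‑oxy)‑6‑methylene‑2‑[(E)‑6‑(ring A unit)‑4‑methylhex‑3‑en‑1‑yl]hept‑2‑en‑5‑ol
Conditions: TBSCl (1.05 equiv), imidazole, CH2Cl2, −20 → 0 °C
Reagents that add atoms: tert‑butyldimethylsilyl chloride, CC(C)(C)[Si](C)(C)Cl
Why: Steric selectivity in silylation should distinguish the unhindered primary allylic hydroxyl from the secondary carbinol flanked by the branched alkene.

Step 17
Reactants: 23 the 1,7‑bis‑silyl ether with free C5 carbinol; 24 acryloyl chloride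
Product: 25 the acrylate of 23 at the C5 carbinol
Conditions: i‑Pr2NEt, DMAP (0.1 equiv), CH2Cl2, −20 → 0 °C
Reagents that add atoms: none
Why: O‑acylation of the secondary carbinol by the acid chloride with a hindered amine base gives the acrylate needed for the second ring closure.

Step 18
Reactants: 25 the C5 acrylate
Product: 26 (S)‑4‑[(TBS‑oxy)methyl]‑5‑{(2Z,6E)‑3‑[(TBS‑oxy)methyl]‑9‑(ring A unit)‑7‑methylnona‑2,6‑dien‑1‑yl}furan‑2(5H)‑one
Conditions: second‑generation Grubbs catalyst RuCl2(=CHPh)(PCy3)(H2IMes) (10 mol %), toluene (0.005 M), 80 °C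
Reagents that add atoms: none
Why: Ring‑closing metathesis of an acrylate of a 2‑substituted allylic alcohol to a 4‑substituted butenolide, in which the ester alkylidene closes onto the 1,1‑disubstituted alkene with release of ethene while the Z‑alkene, a trisubstituted silyl‑protected allylic alcohol, and the two remote alkenes should be too hindered to compete.

Step 19
Reactants: 26 the tris‑TBS butenolide
Product: 27 (S)‑4‑(hydroxymethyl)‑5‑{(2Z,6E)‑3‑(hydroxymethyl)‑9‑[(3S)‑3‑hydroxy‑2,6,6‑trimethylcyclohex‑1‑en‑1‑yl]‑7‑methylnona‑2,6‑dien‑1‑yl}furan‑2(5H)‑one (target)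
Conditions: HF·pyridine, pyridine, THF, 0 °C → rt
Reagents that add atoms: none
Why: Fluoride‑driven desilylation removes all three silyl ethers in a pyridine‑buffered medium that should neither epimerize butenolide C5, nor translactonize onto the new hydroxymethyl group, nor ionize the allylic ring A carbinol.

Compound list
1 | dihydro‑β‑ionone | CC(=O)CCC1=C(C)CCCC1(C)C | starting material
2 | diethyl 4‑(2,6,6‑trimethylcyclohex‑1‑en‑1‑yl)but‑1‑en‑2‑yl phosphate | C=C(CCC1=C(C)CCCC1(C)C)OP(=O)(OCC)OCC | intermediate (not isolated)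
3 | 2‑(but‑3‑yn‑1‑yl)‑1,3,3‑trimethylcyclohex‑1‑ene | C#CCCC1=C(C)CCCC1(C)C | intermediate
4 | 3‑(but‑3‑yn‑1‑yl)‑2,4,4‑trimethylcyclohex‑2‑en‑1‑one | C#CCCC1=C(C)C(=O)CCC1(C)C | intermediate
5 | (S)‑3‑(but‑3‑yn‑1‑yl)‑2,4,4‑trimethylcyclohex‑2‑en‑1‑ol | CC1=C(CCC#C)C(C)(C)CC[C@@H]1O | intermediate
6 | TBS ether of 5 | CC1=C(CCC#C)C(C)(C)CC[C@@H]1O[Si](C)(C)C(C)(C)C | intermediate
7 | (E)‑alkenyldimethylalane from 6 | CC1=C(CC/C(C)=C/[Al](C)C)C(C)(C)CC[C@@H]1O[Si](C)(C)C(C)(C)C | intermediate (not isolated)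
8 | lithium (E)‑alkenyl(butyl)dimethylaluminate | CC1=C(CC/C(C)=C/[Al-](C)(C)CCCC)C(C)(C)CC[C@@H]1O[Si](C)(C)C(C)(C)C.[Li+] | intermediate (not isolated)
9 | (E)‑6‑(ring A unit)‑4‑methylhex‑3‑en‑1‑ol | CC1=C(CC/C(C)=C/CCO)C(C)(C)CC[C@@H]1O[Si](C)(C)C(C)(C)C | intermediate
10 | (E)‑1‑bromo‑6‑(ring A unit)‑4‑methylhex‑3‑ene | CC1=C(CC/C(C)=C/CCBr)C(C)(C)CC[C@@H]1O[Si](C)(C)C(C)(C)C | intermediate
11 | triethyl phosphonoacetate | CCOC(=O)CP(=O)(OCC)OCC | starting material
12 | ethyl (E)‑2‑(diethoxyphosphoryl)‑8‑(ring A unit)‑6‑methyloct‑5‑enoate, C2 epimers | CC1=C(CC/C(C)=C/CCC(C(=O)OCC)P(=O)(OCC)OCC)C(C)(C)CC[C@@H]1O[Si](C)(C)C(C)(C)C | intermediate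
13 | ethyl (E)‑8‑(ring A unit)‑6‑methyl‑2‑methyleneoct‑5‑enoate | CC1=C(CC/C(C)=C/CCC(=C)C(=O)OCC)C(C)(C)CC[C@@H]1O[Si](C)(C)C(C)(C)C | intermediate
14 | (E)‑8‑(ring A unit)‑6‑methyl‑2‑methyleneoct‑5‑enoic acid | CC1=C(CC/C(C)=C/CCC(=C)C(=O)O)C(C)(C)CC[C@@H]1O[Si](C)(C)C(C)(C)C | intermediate
15 | 2‑methylenepropane‑1,3‑diol | C=C(CO)CO | starting material
16 | 2‑[(TBS‑oxy)methyl]prop‑2‑en‑1‑ol | C=C(CO)CO[Si](C)(C)C(C)(C)C | intermediate
17 | 2‑[(TBS‑oxy)methyl]prop‑2‑enal | C=C(C=O)CO[Si](C)(C)C(C)(C)C | intermediate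
18 | (S)‑2‑[(TBS‑oxy)methyl]hexa‑1,5‑dien‑3‑yl diisopinocampheylborinate (configuration of the Ipc groups not encoded in the SMILES here or in step 12) | CC1C(B(O[C@@H](CC=C)C(=C)CO[Si](C)(C)C(C)(C)C)C3CC4CC(C3C)C4(C)C)CC2CC1C2(C)C | intermediate (not isolated)
19 | (S)‑2‑[(TBS‑oxy)methyl]hexa‑1,5‑dien‑3‑ol | O[C@@H](CC=C)C(=C)CO[Si](C)(C)C(C)(C)C | intermediate
20 | (S)‑2‑[(TBS‑oxy)methyl]hexa‑1,5‑dien‑3‑yl (E)‑8‑(ring A unit)‑6‑methyl‑2‑methyleneoct‑5‑enoate | CC1=C(CC/C(C)=C/CCC(=C)C(=O)O[C@@H](CC=C)C(=C)CO[Si](C)(C)C(C)(C)C)C(C)(C)CC[C@@H]1O[Si](C)(C)C(C)(C)C | intermediate (metathesis precursor)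
21 | (S)‑6‑[3‑(TBS‑oxy)prop‑1‑en‑2‑yl]‑3‑[(E)‑6‑(ring A unit)‑4‑methylhex‑3‑en‑1‑yl]‑5,6‑dihydro‑2H‑pyran‑2‑one | CC1=C(CC/C(C)=C/CCC2=CC[C@@H](C(=C)CO[Si](C)(C)C(C)(C)C)OC2=O)C(C)(C)CC[C@@H]1O[Si](C)(C)C(C)(C)C | intermediate (metathesis product)
22 | (2Z,5S)‑7‑(TBS‑oxy)‑6‑methylene‑2‑[(E)‑6‑(ring A unit)‑4‑methylhex‑3‑en‑1‑yl]hept‑2‑ene‑1,5‑diol | CC1=C(CC/C(C)=C/CC/C(CO)=C/C[C@H](O)C(=C)CO[Si](C)(C)C(C)(C)C)C(C)(C)CC[C@@H]1O[Si](C)(C)C(C)(C)C | intermediate
23 | (2Z,5S)‑1,7‑bis(TBS‑oxy)‑6‑methylene‑2‑[(E)‑6‑(ring A unit)‑4‑methylhex‑3‑en‑1‑yl]hept‑2‑en‑5‑ol | CC1=C(CC/C(C)=C/CC/C(CO[Si](C)(C)C(C)(C)C)=C/C[C@H](O)C(=C)CO[Si](C)(C)C(C)(C)C)C(C)(C)CC[C@@H]1O[Si](C)(C)C(C)(C)C | intermediate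
24 | acryloyl chloride | C=CC(=O)Cl | starting material
25 | C5 acrylate of 23 | CC1=C(CC/C(C)=C/CC/C(CO[Si](C)(C)C(C)(C)C)=C/C[C@H](OC(=O)C=C)C(=C)CO[Si](C)(C)C(C)(C)C)C(C)(C)CC[C@@H]1O[Si](C)(C)C(C)(C)C | intermediate
26 | tris‑TBS ether of the target | CC1=C(CC/C(C)=C/CC/C(=C/C[C@@H]2OC(=O)C=C2CO[Si](C)(C)C(C)(C)C)CO[Si](C)(C)C(C)(C)C)C(C)(C)CC[C@@H]1O[Si](C)(C)C(C)(C)C | intermediate
27 | (S)‑4‑(hydroxymethyl)‑5‑{(2Z,6E)‑3‑(hydroxymethyl)‑9‑[(3S)‑3‑hydroxy‑2,6,6‑trimethylcyclohex‑1‑en‑1‑yl]‑7‑methylnona‑2,6‑dien‑1‑yl}furan‑2(5H)‑one | CC1=C(CC/C(C)=C/CC/C(=C/C[C@@H]2OC(=O)C=C2CO)CO)C(C)(C)CC[C@@H]1O | target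

Total step count: 19. Longest linear sequence: 16 steps (steps 1–9 and 13–19, from 1).

Steps most likely to fail

Step 14. The alkylidene formed at the allyl terminus may engage the hindered α‑methylene ester too slowly, so that intermolecular metathesis between allyl termini and catalyst decay outrun ring closure. The fallback sets out from 19, 24 and 10 and returns at 21; it forms the lactone ring with an easy disubstituted alkene and attaches the side chain afterwards by cross‑coupling. Alcohol 19 is acylated with 24 (i‑Pr2NEt, CH2Cl2, 0 °C) to (S)‑2‑[(TBS‑oxy)methyl]hexa‑1,5‑dien‑3‑yl acrylate F1. This is closed with the second‑generation Grubbs catalyst (CH2Cl2, 40 °C) to (S)‑6‑[3‑(TBS‑oxy)prop‑1‑en‑2‑yl]‑5,6‑dihydro‑2H‑pyran‑2‑one F2. α‑Iodination by pyridine conjugate addition, iodination and elimination (I2, pyridine, CH2Cl2) should give the 3‑iodo lactone F3. Bromide 10 is converted with zinc dust and LiCl in THF into the alkylzinc bromide F4, and Negishi coupling of F3 with F4 (PdCl2(dppf), THF, rt) should deliver 21.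

Step 18. The acrylate‑derived alkylidene may close onto the Z‑trisubstituted alkene, giving a six‑membered lactone with loss of the terpenoid chain, in competition with the slower five‑ring closure onto the hindered 1,1‑disubstituted alkene. The fallback sets out from 22 and 24 and returns at 27; it carries the Z‑alkene through the metathesis as an electron‑poor conjugated enal, which the catalyst should not attack. Diol 22 is silylated at the primary hydroxyl with Et3SiCl (imidazole, CH2Cl2, −40 °C) to the primary triethylsilyl ether F5 and acylated with 24 to the acrylate F6. Swern conditions ((COCl)2, DMSO, then Et3N, −78 → −20 °C), which oxidize primary triethylsilyl ethers directly while TBS ethers persist, should give the (Z)‑enal acrylate F7. Ring‑closing metathesis (second‑generation Grubbs catalyst, toluene, 80 °C) then gives the butenolide enal F8. Luche reduction (NaBH4, CeCl3·7H2O, MeOH, −78 °C) reduces only the aldehyde, to the bis‑TBS butenolide allylic alcohol F9, and HF·pyridine gives 27.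

Step 2. Oxidation at the side‑chain allylic or the propargylic methylene, or oxidative degradation of the terminal alkyne, may compete with oxidation of the ring. The fallback sets out from 1 and returns at 6; it introduces the ring oxygen before the alkyne exists. Ketone 1 is protected (ethylene glycol, p‑TsOH, benzene, reflux) as the dioxolane F10 and oxidized with CrO3/3,5‑dimethylpyrazole to the ring enone dioxolane F11. Reduction as in step 3 gives the (S)‑allylic alcohol F12 and silylation as in step 4 gives the TBS ether F13. The ketal is hydrolysed (PPTS, acetone/H2O) to the methyl ketone F14. The Negishi alkyne synthesis of step 1 is then applied to F14, through the enol phosphate F15, and should give 6.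

Further compounds
F1 | step 14 | (S)‑2‑[(TBS‑oxy)methyl]hexa‑1,5‑dien‑3‑yl acrylate | C=CC(=O)O[C@@H](CC=C)C(=C)CO[Si](C)(C)C(C)(C)C
F2 | step 14 | (S)‑6‑[3‑(TBS‑oxy)prop‑1‑en‑2‑yl]‑5,6‑dihydro‑2H‑pyran‑2‑one | O=C1C=CC[C@@H](C(=C)CO[Si](C)(C)C(C)(C)C)O1
F3 | step 14 | (S)‑3‑iodo‑6‑[3‑(TBS‑oxy)prop‑1‑en‑2‑yl]‑5,6‑dihydro‑2H‑pyran‑2‑one | O=C1C(I)=CC[C@@H](C(=C)CO[Si](C)(C)C(C)(C)C)O1
F4 | step 14 | [(E)‑6‑(ring A unit)‑4‑methylhex‑3‑en‑1‑yl]zinc bromide | CC1=C(CC/C(C)=C/CC[Zn]Br)C(C)(C)CC[C@@H]1O[Si](C)(C)C(C)(C)C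
F5 | step 18 | primary triethylsilyl ether of 22 | CC1=C(CC/C(C)=C/CC/C(CO[Si](CC)(CC)CC)=C/C[C@H](O)C(=C)CO[Si](C)(C)C(C)(C)C)C(C)(C)CC[C@@H]1O[Si](C)(C)C(C)(C)C
F6 | step 18 | C5 acrylate of F5 | CC1=C(CC/C(C)=C/CC/C(CO[Si](CC)(CC)CC)=C/C[C@H](OC(=O)C=C)C(=C)CO[Si](C)(C)C(C)(C)C)C(C)(C)CC[C@@H]1O[Si](C)(C)C(C)(C)C
F7 | step 18 | (Z)‑enal acrylate | CC1=C(CC/C(C)=C/CC/C(C=O)=C/C[C@H](OC(=O)C=C)C(=C)CO[Si](C)(C)C(C)(C)C)C(C)(C)CC[C@@H]1O[Si](C)(C)C(C)(C)C
F8 | step 18 | bis‑TBS butenolide (Z)‑enal | CC1=C(CC/C(C)=C/CC/C(=C/C[C@@H]2OC(=O)C=C2CO[Si](C)(C)C(C)(C)C)C=O)C(C)(C)CC[C@@H]1O[Si](C)(C)C(C)(C)C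
F9 | step 18 | bis‑TBS butenolide with free Z‑allylic CH2OH | CC1=C(CC/C(C)=C/CC/C(=C/C[C@@H]2OC(=O)C=C2CO[Si](C)(C)C(C)(C)C)CO)C(C)(C)CC[C@@H]1O[Si](C)(C)C(C)(C)C
F10 | step 2 | 2‑methyl‑2‑[2‑(2,6,6‑trimethylcyclohex‑1‑en‑1‑yl)ethyl]‑1,3‑dioxolane | CC1(CCC2=C(C)CCCC2(C)C)OCCO1
F11 | step 2 | 2,4,4‑trimethyl‑3‑[2‑(2‑methyl‑1,3‑dioxolan‑2‑yl)ethyl]cyclohex‑2‑en‑1‑one | CC1(CCC2=C(C)C(=O)CCC2(C)C)OCCO1
F12 | step 2 | (S)‑2,4,4‑trimethyl‑3‑[2‑(2‑methyl‑1,3‑dioxolan‑2‑yl)ethyl]cyclohex‑2‑en‑1‑ol | CC1=C(CCC2(C)OCCO2)C(C)(C)CC[C@@H]1O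
F13 | step 2 | TBS ether of F12 | CC1=C(CCC2(C)OCCO2)C(C)(C)CC[C@@H]1O[Si](C)(C)C(C)(C)C
F14 | step 2 | 4‑(ring A unit)butan‑2‑one | CC1=C(CCC(C)=O)C(C)(C)CC[C@@H]1O[Si](C)(C)C(C)(C)C
F15 | step 2 | diethyl 4‑(ring A unit)but‑1‑en‑2‑yl phosphate | CC1=C(CCC(=C)OP(=O)(OCC)OCC)C(C)(C)CC[C@@H]1O[Si](C)(C)C(C)(C)C
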